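**Retrosynthetic overview**
1. Target ⇐ tetraol (angeloylation of C6‑OH and C10‑OH only) ⇐ ring‑fusion‑methyl diketo‑diol, by three substrate‑controlled ketone reductions.
2. Angular C1‑methyl ⇐ C‑methylation of the ring‑fusion 1,3‑diketone after the bicycle exists (cis ring fusion).
3. Hydroazulene ⇐ intramolecular Buchner reaction of an orcinol‑derived α‑diazoketone: cyclopentanone and seven‑membered ring (arene ring expansion) form in the same operation; the two aryl OMe groups become C6=O/C10=O and the aryl methyl becomes C8‑Me.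
4. Diazoketone ⇐ methyl ketone ⇐ (S)‑homoallylic tertiary alcohol (C4) ⇐ aryl isopropyl ketone ⇐ 3,5‑dimethoxytoluene + isobutyric anhydride.

Assumption: daucane numbering is used (C1 = methyl‑bearing ring‑fusion carbon, C2–C4 five‑membered ring, C5 = ring‑fusion CH, C6–C10 seven‑membered ring), α = face of the C1 methyl; in step 2 the ligand antipode that gives the (S)‑alcohol is used; 11–13 are drawn as keto tautomers with C1 undefined.

**Step 1**
Reactants: 1 3,5-dimethoxytoluene; 2 isobutyric anhydride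
Product: 4 1-(2,6-dimethoxy-4-methylphenyl)-2-methylpropan-1-one, via aryllithium 3 (not isolated)
Conditions: n-BuLi, TMEDA, THF, 0 °C to rt; then 2, −78 °C to rt; 1 M HCl work-up
Reagents that add atoms: none
Why: Directed ortho-metalation occurs at the carbon flanked by both methoxy groups, and the hindered aryllithium is acylated once by the anhydride because the di-ortho-substituted ketone resists a second addition.

**Step 2**
Reactants: 4 1-(2,6-dimethoxy-4-methylphenyl)-2-methylpropan-1-one; 5 allylboronic acid pinacol ester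
Product: 6 (S)-3-(2,6-dimethoxy-4-methylphenyl)-2-methylhex-5-en-3-ol
Conditions: CuF(PPh3)3·2EtOH (5 mol %), iPr-DuPHOS (10 mol %), La(OiPr)3 (7.5 mol %), DMF, −40 to 0 °C
Reagents that add atoms: none
Why: Copper-catalysed enantioselective allylboration of a ketone through a chiral allylcopper species sets the C4 carbinol, with facial discrimination between the aryl and isopropyl groups.

**Step 3**
Reactants: 6 (S)-3-(2,6-dimethoxy-4-methylphenyl)-2-methylhex-5-en-3-ol
Product: 7 (S)-triethyl{[3-(2,6-dimethoxy-4-methylphenyl)-2-methylhex-5-en-3-yl]oxy}silane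
Conditions: TESOTf, 2,6-lutidine, CH2Cl2, 0 °C to rt
Reagents that add atoms: triethylsilyl trifluoromethanesulfonate, CC[Si](CC)(CC)OS(=O)(=O)C(F)(F)F
Why: Silylation of the tertiary alcohol so that the later carbenoid cannot undergo O–H insertion.

**Step 4**
Reactants: 7 (S)-triethyl{[3-(2,6-dimethoxy-4-methylphenyl)-2-methylhex-5-en-3-yl]oxy}silane
Product: 8 (S)-4-(2,6-dimethoxy-4-methylphenyl)-5-methyl-4-(triethylsilyloxy)hexan-2-one
Conditions: PdCl2 (10 mol %), CuCl, O2 (1 atm), DMF–H2O 7:1, rt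
Reagents that add atoms: water, O
Why: Tsuji–Wacker oxidation; Markovnikov hydroxypalladation of the terminal alkene gives the methyl ketone.

**Step 5**
Reactants: 8 (S)-4-(2,6-dimethoxy-4-methylphenyl)-5-methyl-4-(triethylsilyloxy)hexan-2-one
Product: 10 (S)-1-diazo-4-(2,6-dimethoxy-4-methylphenyl)-5-methyl-4-(triethylsilyloxy)hexan-2-one, via trifluoroacetyl diketone 9 (not isolated)
Conditions: LiHMDS, THF, −78 °C; CF3CO2CH2CF3; then p-ABSA, Et3N, MeCN, rt
Reagents that add atoms: 4-acetamidobenzenesulfonyl azide, CC(=O)Nc1ccc(cc1)S(=O)(=O)N=[N+]=[N-]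
Why: Detrifluoroacetylative diazo transfer (Danheiser); kinetic deprotonation takes the methyl group because the other α‑CH2 is neopentyl.

**Step 6**
Reactants: 10 (S)-1-diazo-4-(2,6-dimethoxy-4-methylphenyl)-5-methyl-4-(triethylsilyloxy)hexan-2-one
Product: 12 (3S,3aS)-3-hydroxy-6-methyl-3-(propan-2-yl)-3,3a,5,8a-tetrahydroazulene-1,4,8(2H)-trione, via Buchner cycloadduct 11 (not isolated)
Conditions: Rh2(OAc)4 (1 mol %), CH2Cl2, 40 °C, slow addition; then 1 M HCl, THF, 0 °C to rt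
Reagents that add atoms: water, O
Why: Intramolecular Buchner reaction: the rhodium carbenoid cyclopropanates the ipso–ortho bond of the electron-rich arene and the norcaradiene opens (6π) to the cyclopentanone-fused cycloheptatriene, so both rings form in one operation; acid then cleaves both enol ethers and the silyl ether, C1 becomes an enolised 1,3-diketone carbon, and C5 (α to the C6 ketone) equilibrates to the epimer with C6 trans to the isopropyl group and hydrogen-bonded to the C4 hydroxyl.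

**Step 7**
Reactants: 12 (3S,3aS)-3-hydroxy-6-methyl-3-(propan-2-yl)-3,3a,5,8a-tetrahydroazulene-1,4,8(2H)-trione
Product: 13 (3S,3aR,4R)-3,4-dihydroxy-6-methyl-3-(propan-2-yl)-3,3a,4,5-tetrahydroazulene-1,8(2H,8aH)-dione
Conditions: Me4NBH(OAc)3, MeCN–AcOH 1:1, −30 °C
Reagents that add atoms: none
Why: Evans–Saksena reduction: hydride is delivered from the C4 alkoxyborohydride to C6 on the face of the C4 hydroxyl, giving the anti-1,3-diol (6α‑OH), while the enolised 1,3-diketone is inert.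

**Step 8**
Reactants: 13 (3S,3aR,4R)-3,4-dihydroxy-6-methyl-3-(propan-2-yl)-3,3a,4,5-tetrahydroazulene-1,8(2H,8aH)-dione
Product: 14 (3S,3aR,4R,8aR)-3,4-dihydroxy-6,8a-dimethyl-3-(propan-2-yl)-3,3a,4,5-tetrahydroazulene-1,8(2H,8aH)-dione
Conditions: K2CO3, MeI, acetone, rt
Reagents that add atoms: iodomethane, CI
Why: C-alkylation of the 2-substituted 1,3-diketone (the only acidic site once C6 is reduced); MeI approaches C1 on the face of H5, anti to the C5–C6 bond, giving the cis ring fusion.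

**Step 9**
Reactants: 14 (3S,3aR,4R,8aR)-3,4-dihydroxy-6,8a-dimethyl-3-(propan-2-yl)-3,3a,4,5-tetrahydroazulene-1,8(2H,8aH)-dione
Product: 15 (1R,3S,3aR,4R,8aR)-1,3,4-trihydroxy-6,8a-dimethyl-3-(propan-2-yl)-2,3,3a,4,5,8a-hexahydroazulen-8(1H)-one
Conditions: Me4NBH(OAc)3, MeCN–AcOH 1:1, −20 to 0 °C
Reagents that add atoms: none
Why: Evans–Saksena reduction: the β‑C4 hydroxyl delivers hydride to the β‑face of the C2 ketone, giving 2α‑OH (cis to the methyl), while the C10 enone has no suitably placed hydroxyl and is left.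

**Step 10**
Reactants: 15 (1R,3S,3aR,4R,8aR)-1,3,4-trihydroxy-6,8a-dimethyl-3-(propan-2-yl)-2,3,3a,4,5,8a-hexahydroazulen-8(1H)-one
Product: 16 (1R,3S,3aR,4R,8R,8aR)-6,8a-dimethyl-3-(propan-2-yl)-1,2,3,3a,4,5,8,8a-octahydroazulene-1,3,4,8-tetrol
Conditions: NaBH4, CeCl3·7H2O, MeOH, −78 °C
Reagents that add atoms: none
Why: Luche 1,2-reduction of the enone from the convex α‑face (anti to the C1–C2 bond of the cis-fused cyclopentane) gives the 10β allylic alcohol.

**Step 11**
Reactants: 16 (1R,3S,3aR,4R,8R,8aR)-6,8a-dimethyl-3-(propan-2-yl)-1,2,3,3a,4,5,8,8a-octahydroazulene-1,3,4,8-tetrol; 17 angelic acid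
Product: 19 (1R,3S,3aR,4R,8R,8aR)-1,3-dihydroxy-6,8a-dimethyl-3-(propan-2-yl)-1,2,3,3a,4,5,8,8a-octahydroazulene-4,8-diyl bis[(Z)-2-methylbut-2-enoate], via mixed anhydride 18 (not isolated)
Conditions: 17 (3 equiv), 2,4,6-trichlorobenzoyl chloride, Et3N, PhMe, rt; then 16, PhMe, 75 °C
Reagents that add atoms: none
Why: Yamaguchi-type mixed-anhydride acylation without DMAP keeps the Z geometry; C6‑OH and the allylic C10‑OH react, while the tertiary C4‑OH and the C2‑OH (neopentyl, flanked on its face by the angular methyl and the isopropyl group) are expected to stay free.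

**Compound list**
1 | 3,5-dimethoxytoluene | COc1cc(C)cc(OC)c1 | starting material
2 | isobutyric anhydride | CC(C)C(=O)OC(=O)C(C)C | starting material
3 | (2,6-dimethoxy-4-methylphenyl)lithium | [Li]c1c(OC)cc(C)cc1OC | intermediate
4 | 1-(2,6-dimethoxy-4-methylphenyl)-2-methylpropan-1-one | CC(C)C(=O)c1c(OC)cc(C)cc1OC | intermediate
5 | allylboronic acid pinacol ester | C=CCB1OC(C)(C)C(C)(C)O1 | starting material
6 | (S)-3-(2,6-dimethoxy-4-methylphenyl)-2-methylhex-5-en-3-ol | C=CC[C@](O)(C(C)C)c1c(OC)cc(C)cc1OC | intermediate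
7 | (S)-triethyl{[3-(2,6-dimethoxy-4-methylphenyl)-2-methylhex-5-en-3-yl]oxy}silane | C=CC[C@](O[Si](CC)(CC)CC)(C(C)C)c1c(OC)cc(C)cc1OC | intermediate
8 | (S)-4-(2,6-dimethoxy-4-methylphenyl)-5-methyl-4-(triethylsilyloxy)hexan-2-one | CC(=O)C[C@](O[Si](CC)(CC)CC)(C(C)C)c1c(OC)cc(C)cc1OC | intermediate
9 | (S)-6-(2,6-dimethoxy-4-methylphenyl)-1,1,1-trifluoro-7-methyl-6-(triethylsilyloxy)octane-2,4-dione | FC(F)(F)C(=O)CC(=O)C[C@](O[Si](CC)(CC)CC)(C(C)C)c1c(OC)cc(C)cc1OC | intermediate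
10 | (S)-1-diazo-4-(2,6-dimethoxy-4-methylphenyl)-5-methyl-4-(triethylsilyloxy)hexan-2-one | [N-]=[N+]=CC(=O)C[C@](O[Si](CC)(CC)CC)(C(C)C)c1c(OC)cc(C)cc1OC | intermediate
11 | (3S)-4,8-dimethoxy-6-methyl-3-(propan-2-yl)-3-(triethylsilyloxy)-3,8a-dihydroazulen-1(2H)-one | O=C1C[C@](O[Si](CC)(CC)CC)(C(C)C)C2=C(OC)C=C(C)C=C(OC)C12 | intermediate
12 | (3S,3aS)-3-hydroxy-6-methyl-3-(propan-2-yl)-3,3a,5,8a-tetrahydroazulene-1,4,8(2H)-trione | O=C1CC(C)=CC(=O)C2C(=O)C[C@](O)(C(C)C)[C@@H]12 | intermediate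
13 | (3S,3aR,4R)-3,4-dihydroxy-6-methyl-3-(propan-2-yl)-3,3a,4,5-tetrahydroazulene-1,8(2H,8aH)-dione | O[C@@H]1CC(C)=CC(=O)C2C(=O)C[C@](O)(C(C)C)[C@@H]12 | intermediate
14 | (3S,3aR,4R,8aR)-3,4-dihydroxy-6,8a-dimethyl-3-(propan-2-yl)-3,3a,4,5-tetrahydroazulene-1,8(2H,8aH)-dione | O[C@@H]1CC(C)=CC(=O)[C@@]2(C)C(=O)C[C@](O)(C(C)C)[C@@H]12 | intermediate
15 | (1R,3S,3aR,4R,8aR)-1,3,4-trihydroxy-6,8a-dimethyl-3-(propan-2-yl)-2,3,3a,4,5,8a-hexahydroazulen-8(1H)-one | O[C@@H]1CC(C)=CC(=O)[C@@]2(C)[C@H](O)C[C@](O)(C(C)C)[C@@H]12 | intermediate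
16 | (1R,3S,3aR,4R,8R,8aR)-6,8a-dimethyl-3-(propan-2-yl)-1,2,3,3a,4,5,8,8a-octahydroazulene-1,3,4,8-tetrol | O[C@@H]1CC(C)=C[C@@H](O)[C@@]2(C)[C@H](O)C[C@](O)(C(C)C)[C@@H]12 | intermediate
17 | angelic acid, (Z)-2-methylbut-2-enoic acid | C/C=C(/C)C(=O)O | starting material
18 | (Z)-2-methylbut-2-enoic 2,4,6-trichlorobenzoic anhydride | C/C=C(/C)C(=O)OC(=O)c1c(Cl)cc(Cl)cc1Cl | intermediate
19 | CNP0249167.1, (1R,3S,3aR,4R,8R,8aR)-1,3-dihydroxy-6,8a-dimethyl-3-(propan-2-yl)-1,2,3,3a,4,5,8,8a-octahydroazulene-4,8-diyl bis[(Z)-2-methylbut-2-enoate] | C/C=C(/C)C(=O)O[C@@H]1CC(C)=C[C@@H](OC(=O)/C(C)=C\C)[C@@]2(C)[C@H](O)C[C@](O)(C(C)C)[C@@H]12 | target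

**Totals**
Total step count: 11. Longest linear sequence: 11 steps (1 → 19).

**Three steps most likely to fail**

Step 6. The 2,6-dimethoxyarene may divert the carbenoid (oxonium ylide at the silyl ether, dimerisation), the 8a‑H trienone is labile, and the acid step can eliminate the tertiary C4 oxygen to the C4=C5 enone. Fallback, setting out from 8 and coming back at 12: the lithium enolate of 8 is C‑acylated with Boc2O to the tert-butyl β‑keto ester F1, Regitz diazo transfer (p-ABSA, Et3N) gives the diazo keto ester F2, and the more stabilised acceptor/acceptor carbenoid (Rh2(esp)2 or Cu(hfacac)2, PhMe, 80 °C) gives the 8a-tert-butoxycarbonyl azulenone F3, which has no labile 8a‑hydrogen; TFA–water then cleaves the enol ethers, the silyl ether and the tert-butyl ester, and the β‑keto acid decarboxylates to 12.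

Step 8. O‑methylation can compete, and attack on the other face would give the trans-fused C1 epimer, since the C4 isopropyl group sits on the face that must be attacked. Fallback, setting out from 13 and coming back at 14: the α‑C6 hydroxyl is silylated with (bromomethyl)chlorodimethylsilane/imidazole to the bromomethylsilyl ether F4, Cs2CO3 closes a six-membered ring by intramolecular C‑alkylation that can only reach the α‑face of C1, giving the oxasilinane F5, and TBAF in wet DMF protodesilylates the C–Si bond to release the C1 methyl and the C6 hydroxyl, i.e. 14.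

Step 11. Discrimination between the two neopentyl secondary alcohols (C10‑OH wanted, C2‑OH not) in a slow, hindered acylation is uncertain. Fallback, setting out from 15 and coming back at 19: mono-angeloylation of the least hindered C6 hydroxyl (same mixed anhydride, 1.2 equiv) gives the 6-angelate F6, TESCl/imidazole/DMAP protects C2‑OH as the silyl ether F7, Luche reduction gives the 10β-alcohol F8, a second angeloylation gives the silyl-protected diester F9, and HF·pyridine releases 19.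

**Further compounds**
F1 | step 6 | tert-butyl (S)-5-(2,6-dimethoxy-4-methylphenyl)-6-methyl-3-oxo-5-(triethylsilyloxy)heptanoate | CC(C)(C)OC(=O)CC(=O)C[C@](O[Si](CC)(CC)CC)(C(C)C)c1c(OC)cc(C)cc1OC
F2 | step 6 | tert-butyl (S)-2-diazo-5-(2,6-dimethoxy-4-methylphenyl)-6-methyl-3-oxo-5-(triethylsilyloxy)heptanoate | CC(C)(C)OC(=O)C(=[N+]=[N-])C(=O)C[C@](O[Si](CC)(CC)CC)(C(C)C)c1c(OC)cc(C)cc1OC
F3 | step 6 | tert-butyl (3S)-4,8-dimethoxy-6-methyl-1-oxo-3-(propan-2-yl)-3-(triethylsilyloxy)-2,3-dihydroazulene-8a(1H)-carboxylate | O=C1C[C@](O[Si](CC)(CC)CC)(C(C)C)C2=C(OC)C=C(C)C=C(OC)C12C(=O)OC(C)(C)C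
F4 | step 8 | 6-O-[(bromomethyl)dimethylsilyl] ether of 13 | BrC[Si](C)(C)O[C@@H]1CC(C)=CC(=O)C2C(=O)C[C@](O)(C(C)C)[C@@H]12
F5 | step 8 | oxasilinane from F4, C1–CH2–SiMe2–O–C6 bridged diketone | C[Si]3(C)O[C@@H]1CC(C)=CC(=O)[C@@]2(C3)C(=O)C[C@](O)(C(C)C)[C@@H]12
F6 | step 11 | 6-O-angelate of 15 | C/C=C(/C)C(=O)O[C@@H]1CC(C)=CC(=O)[C@@]2(C)[C@H](O)C[C@](O)(C(C)C)[C@@H]12
F7 | step 11 | 2-O-triethylsilyl ether of F6 | C/C=C(/C)C(=O)O[C@@H]1CC(C)=CC(=O)[C@@]2(C)[C@H](O[Si](CC)(CC)CC)C[C@](O)(C(C)C)[C@@H]12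
F8 | step 11 | 10β-alcohol from F7 | C/C=C(/C)C(=O)O[C@@H]1CC(C)=C[C@@H](O)[C@@]2(C)[C@H](O[Si](CC)(CC)CC)C[C@](O)(C(C)C)[C@@H]12
F9 | step 11 | 2-O-triethylsilyl ether of 19 | C/C=C(/C)C(=O)O[C@@H]1CC(C)=C[C@@H](OC(=O)/C(C)=C\C)[C@@]2(C)[C@H](O[Si](CC)(CC)CC)C[C@](O)(C(C)C)[C@@H]12
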